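With the chain numbered from the ester carbonyl (C1), the target is a 2,5-trans oxolane (ring O, C5–C8) whose C5 bears the ring oxygen and the exocyclic methylene C4 leading to C3. Both bonds at that site, O–C5 and C3–C4, are disconnected across a terminal C4=C5 alkene. One palladium-catalysed carboetherification adds the C8 alkoxide and a C1–C3 alkenyl bromide across this alkene, closing the ring and setting C5 trans to C8. Its precursor is (2S)-1-(benzyloxy)hex-5-en-2-ol: the carbinol is C8 and the benzyloxymethyl arm is the latent alkyne carbon C9. The enyne–bromodiene tail follows by Sonogashira coupling and Wittig bromomethylenation.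

Key step: step 3

Remark: carbon numbers C1–C20 follow the chain from the ester carbonyl to the brominated carbon; silyl ether 4 is taken as a purchased material; zirconocene compounds are written in SMILES with σ-bonded cyclopentadienyl rings as notation only.

Step 1
Reactants: 1 (S)-benzyl glycidyl ether [(2S)-2-[(benzyloxy)methyl]oxirane]; 2 allylmagnesium bromide (CH2=CHCH2MgBr)
Product: 3 (2S)-1-(benzyloxy)hex-5-en-2-ol
Conditions: CuI (10 mol%), THF, −40 to 0 °C; aq NH4Cl
Reagents that add atoms: none
Why: Copper-catalysed Grignard opening of a terminal epoxide is an SN2 attack at the unsubstituted carbon, so the allyl group should add at CH2 only and the existing stereocentre (the future C8) is carried over unchanged as the S carbinol.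

Step 2
Reactants: 4 tert-butyldimethyl(prop-2-yn-1-yloxy)silane
Product: 6 {[(2E)-3-bromoprop-2-en-1-yl]oxy}(tert-butyl)dimethylsilane, via alkenylzirconocene chloride 5 (not isolated)
Conditions: Cp2Zr(H)Cl, THF, rt; then NBS, 0 °C
Reagents that add atoms: N-bromosuccinimide, O=C1CCC(=O)N1Br
Why: Hydrozirconation–bromination: Cp2Zr(H)Cl adds syn across the terminal alkyne with zirconium on the terminal carbon and N-bromosuccinimide cleaves the C–Zr bond with retention, which should give the E-bromoalkene alone; the E isomer is wanted because its bromine has no anti β-hydrogen and so resists dehydrobromination by alkoxide in step 3.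

Step 3
Reactants: 3 (2S)-1-(benzyloxy)hex-5-en-2-ol; 6 {[(2E)-3-bromoprop-2-en-1-yl]oxy}(tert-butyl)dimethylsilane (1.5 equiv)
Product: 7 {[(2E)-4-[(2S,5S)-5-[(benzyloxy)methyl]oxolan-2-yl]but-2-en-1-yl]oxy}(tert-butyl)dimethylsilane (2,5-trans)
Conditions: Pd2(dba)3 (2 mol%), DPEphos [bis(2-diphenylphosphinophenyl) ether] (4 mol%), NaOtBu (2 equiv), THF, 65 °C
Reagents that add atoms: none
Why: Zerovalent palladium inserts into the C3–Br bond of 6, the deprotonated hydroxyl of 3 replaces bromide on palladium, the C4=C5 alkene inserts syn into the Pd–O bond to form O–C5, and C–C reductive elimination from the resulting alkylpalladium joins C4 to C3 with the E-alkene intact. The closest known reaction type is the palladium-catalysed carboetherification of γ-hydroxy terminal alkenes with aryl or alkenyl bromides, a known reaction applied here to a new pair of partners. The oxolane closes in a 5-exo syn-oxypalladation. The new stereocentre C5 is controlled by the existing C8 centre, because in the organised cyclic insertion transition state the benzyloxymethyl group lies pseudo-equatorial and the C4 methylene ends up on the opposite face of the ring. The step needs trans selectivity and suppression of β-hydride elimination from the palladium alkoxide and the alkylpalladium; the first is secured by the substrate class (one substituent at the carbinol, unsubstituted terminal alkene), the second by the wide-bite-angle chelating bisphosphine. The benzyl ether next to the alkoxide cannot migrate as a silyl group could, and the remote TBS ether is inert to NaOtBu.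

Step 4
Reactants: 7 {[(2E)-4-[(2S,5S)-5-[(benzyloxy)methyl]oxolan-2-yl]but-2-en-1-yl]oxy}(tert-butyl)dimethylsilane
Product: 8 [(2S,5R)-5-{4-[(tert-butyldimethylsilyl)oxy]butyl}oxolan-2-yl]methanol
Conditions: H2 (1 atm), 10% Pd/C, EtOAc, rt
Reagents that add atoms: none
Why: Heterogeneous hydrogenation over Pd/C should saturate the C2=C3 alkene and hydrogenolyse the benzyl ether in the same operation, while neutral aprotic ethyl acetate keeps the TBS ether in place and no stereocentre is involved.

Step 5
Reactants: 8 [(2S,5R)-5-{4-[(tert-butyldimethylsilyl)oxy]butyl}oxolan-2-yl]methanol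
Product: 9 (2S,5R)-5-{4-[(tert-butyldimethylsilyl)oxy]butyl}oxolane-2-carbaldehyde
Conditions: TEMPO (10 mol%), PhI(OAc)2, CH2Cl2, rt
Reagents that add atoms: none
Why: The TEMPO/PhI(OAc)2 oxidation (oxoammonium-mediated alcohol oxidation) stops at the aldehyde in dry CH2Cl2 and uses no amine base, so C8, now α to a carbonyl group, should keep its configuration.

Step 6
Reactants: 9 (2S,5R)-5-{4-[(tert-butyldimethylsilyl)oxy]butyl}oxolane-2-carbaldehyde
Product: 10 tert-butyl{4-[(2R,5S)-5-ethynyloxolan-2-yl]butoxy}dimethylsilane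
Conditions: dimethyl (1-diazo-2-oxopropyl)phosphonate, K2CO3, MeOH, 0 °C to rt
Reagents that add atoms: dimethyl (1-diazo-2-oxopropyl)phosphonate, CC(=O)C(=[N+]=[N-])P(=O)(OC)OC
Why: Ohira–Bestmann (Seyferth–Gilbert) homologation: methanolysis of the reagent releases the diazomethylphosphonate anion, which adds to the aldehyde, loses dimethyl phosphate and then N2 with a 1,2-hydride shift to give the terminal alkyne C9≡C10, under carbonate conditions mild enough that α-alkoxy aldehydes normally keep their configuration and primary TBS ethers survive.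

Step 7
Reactants: 10 tert-butyl{4-[(2R,5S)-5-ethynyloxolan-2-yl]butoxy}dimethylsilane
Product: 13 4-[(2R,5S)-5-ethynyloxolan-2-yl]butanoic acid, via primary alcohol 11 (not isolated), via aldehyde 12 (not isolated)
Conditions: CrO3, H2SO4, H2O, acetone, 0 °C
Reagents that add atoms: water, O
Why: Jones oxidation: the aqueous sulfuric acid hydrolyses the primary TBS ether and chromic acid oxidises the freed C1 alcohol through the aldehyde hydrate to the carboxylic acid in the same flask, conditions to which a terminal alkyne and the ring ether are inert.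

Step 8
Reactants: 13 4-[(2R,5S)-5-ethynyloxolan-2-yl]butanoic acid
Product: 14 methyl 4-[(2R,5S)-5-ethynyloxolan-2-yl]butanoate
Conditions: MeI, K2CO3, DMF, rt
Reagents that add atoms: iodomethane, CI
Why: SN2 O-methylation of the potassium carboxylate by iodomethane should give the methyl ester cleanly, since carbonate is too weak a base to deprotonate the terminal alkyne.

Step 9
Reactants: 15 hept-6-yn-1-ol
Product: 17 (6E)-7-iodohept-6-en-1-ol, via zirconated alkenyl alkoxide 16 (not isolated)
Conditions: Cp2Zr(H)Cl (2.2 equiv), THF, rt; then I2, 0 °C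
Reagents that add atoms: iodine, II
Why: Hydrozirconation–iodination: one equivalent of Cp2Zr(H)Cl is consumed by the hydroxyl group as a zirconium alkoxide, the second adds syn to the alkyne with zirconium on the terminal carbon, and iodine cleaves the C–Zr bond with retention, so only the E-iodoalkene (C11=C12) should form.

Step 10
Reactants: 17 (6E)-7-iodohept-6-en-1-ol
Product: 18 (6E)-7-iodohept-6-enal
Conditions: TEMPO (10 mol%), PhI(OAc)2, CH2Cl2, rt
Reagents that add atoms: none
Why: The same TEMPO/PhI(OAc)2 alcohol oxidation should give the aldehyde without over-oxidation and without touching the alkenyl iodide.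

Step 11
Reactants: 18 (6E)-7-iodohept-6-enal
Product: 19 (2E,8E)-9-iodonona-2,8-dienal
Conditions: Ph3P=CHCHO (1.1 equiv), toluene, 80 °C
Reagents that add atoms: (triphenylphosphoranylidene)acetaldehyde, O=CC=P(c1ccccc1)(c1ccccc1)c1ccccc1
Why: Wittig reaction with a formyl-stabilised ylide, which as a stabilised ylide should give the E-enal (C17=C18) and reacts much faster with the aliphatic aldehyde than with the less electrophilic product enal.

Step 12
Reactants: 14 methyl 4-[(2R,5S)-5-ethynyloxolan-2-yl]butanoate; 19 (2E,8E)-9-iodonona-2,8-dienal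
Product: 20 methyl 4-[(2R,5S)-5-[(3E,9E)-11-oxoundeca-3,9-dien-1-yn-1-yl]oxolan-2-yl]butanoate
Conditions: PdCl2(PPh3)2 (5 mol%), CuI (10 mol%), Et3N, THF, rt
Reagents that add atoms: none
Why: Sonogashira coupling: zerovalent palladium formed in the flask inserts into the C–I bond with retention of the E geometry, the copper acetylide of 14 transmetalates and reductive elimination forms C10–C11, while the tertiary amine cannot condense with the enal and the ester is inert.

Step 13
Reactants: 20 methyl 4-[(2R,5S)-5-[(3E,9E)-11-oxoundeca-3,9-dien-1-yn-1-yl]oxolan-2-yl]butanoate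
Product: 21 methyl 4-[(2R,5S)-5-[(3E,9E,11Z)-12-bromododeca-3,9,11-trien-1-yn-1-yl]oxolan-2-yl]butanoate (CNP0231094.3)
Conditions: (bromomethyl)triphenylphosphonium bromide, KOtBu, THF, −78 °C; then 20, −78 °C to rt
Reagents that add atoms: (bromomethyl)triphenylphosphonium bromide, BrC[P+](c1ccccc1)(c1ccccc1)c1ccccc1.[Br-]
Why: Wittig reaction with the non-stabilised bromomethylene ylide under lithium-free, low-temperature kinetic control proceeds through the cis-oxaphosphetane and should give the Z-bromoalkene (C19=C20), leaving the ester, the enyne and the E-alkenes untouched.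

Compound list
1 | (S)-benzyl glycidyl ether, (2S)-2-[(benzyloxy)methyl]oxirane | C1[C@@H](COCc2ccccc2)O1 | starting material
2 | allylmagnesium bromide | C=CC[Mg]Br | starting material
3 | (2S)-1-(benzyloxy)hex-5-en-2-ol | C=CCC[C@@H](COCc1ccccc1)O | intermediate
4 | tert-butyldimethyl(prop-2-yn-1-yloxy)silane | C#CCO[Si](C)(C)C(C)(C)C | starting material
5 | Cp2Zr(Cl)[(E)-CH=CHCH2OTBS], [(1E)-3-{[tert-butyl(dimethyl)silyl]oxy}prop-1-en-1-yl]chlorobis(cyclopentadienyl)zirconium | CC(C)(C)[Si](C)(C)OC/C=C/[Zr](Cl)(C1C=CC=C1)C1C=CC=C1 | intermediate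
6 | {[(2E)-3-bromoprop-2-en-1-yl]oxy}(tert-butyl)dimethylsilane | Br/C=C/CO[Si](C)(C)C(C)(C)C | intermediate
7 | {[(2E)-4-[(2S,5S)-5-[(benzyloxy)methyl]oxolan-2-yl]but-2-en-1-yl]oxy}(tert-butyl)dimethylsilane | CC(C)(C)[Si](C)(C)OC/C=C/C[C@@H]1CC[C@@H](COCc2ccccc2)O1 | intermediate
8 | [(2S,5R)-5-{4-[(tert-butyldimethylsilyl)oxy]butyl}oxolan-2-yl]methanol | CC(C)(C)[Si](C)(C)OCCCC[C@@H]1CC[C@@H](CO)O1 | intermediate
9 | (2S,5R)-5-{4-[(tert-butyldimethylsilyl)oxy]butyl}oxolane-2-carbaldehyde | CC(C)(C)[Si](C)(C)OCCCC[C@@H]1CC[C@@H](C=O)O1 | intermediate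
10 | tert-butyl{4-[(2R,5S)-5-ethynyloxolan-2-yl]butoxy}dimethylsilane | CC(C)(C)[Si](C)(C)OCCCC[C@@H]1CC[C@@H](C#C)O1 | intermediate
11 | 4-[(2R,5S)-5-ethynyloxolan-2-yl]butan-1-ol | OCCCC[C@@H]1CC[C@@H](C#C)O1 | intermediate
12 | 4-[(2R,5S)-5-ethynyloxolan-2-yl]butanal | O=CCCC[C@@H]1CC[C@@H](C#C)O1 | intermediate
13 | 4-[(2R,5S)-5-ethynyloxolan-2-yl]butanoic acid | OC(=O)CCC[C@@H]1CC[C@@H](C#C)O1 | intermediate
14 | methyl 4-[(2R,5S)-5-ethynyloxolan-2-yl]butanoate | COC(=O)CCC[C@@H]1CC[C@@H](C#C)O1 | intermediate
15 | hept-6-yn-1-ol | OCCCCCC#C | starting material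
16 | Cp2Zr(Cl)–O(CH2)5–CH=CH–Zr(Cl)Cp2, the (E)-alkenylzirconocene chloride whose oxygen carries a second Cp2ZrCl unit | Cl[Zr](OCCCCC/C=C/[Zr](Cl)(C1C=CC=C1)C1C=CC=C1)(C1C=CC=C1)C1C=CC=C1 | intermediate
17 | (6E)-7-iodohept-6-en-1-ol | OCCCCC/C=C/I | intermediate
18 | (6E)-7-iodohept-6-enal | O=CCCCC/C=C/I | intermediate
19 | (2E,8E)-9-iodonona-2,8-dienal | O=C/C=C/CCCC/C=C/I | intermediate
20 | methyl 4-[(2R,5S)-5-[(3E,9E)-11-oxoundeca-3,9-dien-1-yn-1-yl]oxolan-2-yl]butanoate | COC(=O)CCC[C@@H]1CC[C@@H](C#C/C=C/CCCC/C=C/C=O)O1 | intermediate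
21 | methyl 4-[(2R,5S)-5-[(3E,9E,11Z)-12-bromododeca-3,9,11-trien-1-yn-1-yl]oxolan-2-yl]butanoate | COC(=O)CCC[C@@H]1CC[C@@H](C#C/C=C/CCCC/C=C/C=C\Br)O1 | target

Total step count: 13.
Longest linear sequence: 9 steps (1, 3, 4, 5, 6, 7, 8, 12, 13; the branch through step 2 is equally long).

Steps most likely to fail

Step 3. β-Hydride elimination could compete, either from the palladium alkoxide (oxidising the carbinol and reducing the bromide) or from the alkylpalladium after ring closure. Trans selectivity could also be incomplete, or the alkenyl bromide could be consumed by base. The fallback sets out from 3 and returns at 8, and builds the ring and the C3–C4 bond in separate known operations.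
- Cobalt-catalysed aerobic oxidative cyclisation of 3 (Mukaiyama cyclisation; Co(modp)2 with modp = 1-morpholinocarbamoyl-4,4-dimethylpentane-1,3-dionate, O2, t-BuOOH, i-PrOH, 55 °C) is reliably trans-selective for pent-4-en-1-ols of this type. It should give [(2S,5S)-5-[(benzyloxy)methyl]oxolan-2-yl]methanol F1, with C4 as a hydroxymethyl group.
- Tf2O and 2,6-lutidine (CH2Cl2, −78 °C) would convert it into [(2S,5S)-5-[(benzyloxy)methyl]oxolan-2-yl]methyl trifluoromethanesulfonate F2.
- Deprotonation of 4 with n-BuLi (THF, −78 °C) gives (3-{[tert-butyl(dimethyl)silyl]oxy}prop-1-yn-1-yl)lithium F3. This should displace the triflate in THF/DMPU to give {[4-[(2S,5S)-5-[(benzyloxy)methyl]oxolan-2-yl]but-2-yn-1-yl]oxy}(tert-butyl)dimethylsilane F4.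
- Hydrogenation over 10% Pd/C in EtOAc would then reduce the alkyne fully and remove the benzyl group, arriving at 8.

Step 6. Enolisation of the α-alkoxy aldehyde in basic methanol could erode the configuration at C8, and with it the trans relationship, before the homologation is complete. The fallback sets out from 9 and returns at 10 by a Corey–Fuchs sequence, whose olefination stage is not basic.
- CBr4 and PPh3 (CH2Cl2, 0 °C) should give tert-butyl{4-[(2R,5S)-5-(2,2-dibromoethenyl)oxolan-2-yl]butoxy}dimethylsilane F5.
- Two equivalents of n-BuLi (THF, −78 °C) would bring about bromine–lithium exchange, α-elimination and Fritsch–Buttenberg–Wiechell rearrangement to {[(2S,5R)-5-(4-{[tert-butyl(dimethyl)silyl]oxy}butyl)oxolan-2-yl]ethynyl}lithium F6.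
- An aqueous quench gives 10.

Step 13. Incomplete kinetic control in the oxaphosphetane formation could erode the Z selectivity at C19=C20 and give geometric isomers that are hard to separate at the last stage. The fallback sets out from 20 and returns at 21, and fixes the geometry by a stereoselective reduction in place of an olefination.
- Dibromo-olefination of 20 (CBr4, PPh3, CH2Cl2, 0 °C) should give methyl 4-[(2R,5S)-5-[(3E,9E)-12,12-dibromododeca-3,9,11-trien-1-yn-1-yl]oxolan-2-yl]butanoate F7.
- Palladium-catalysed hydrodebromination (Pd(PPh3)4, one equivalent of Bu3SnH added slowly, toluene, rt) should then remove selectively the bromine trans to the diene chain. That C–Br bond undergoes oxidative addition faster, and the Z-bromide 21 is left.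

Further compounds
F1 | step 3 | [(2S,5S)-5-[(benzyloxy)methyl]oxolan-2-yl]methanol | OC[C@@H]1CC[C@@H](COCc2ccccc2)O1
F2 | step 3 | [(2S,5S)-5-[(benzyloxy)methyl]oxolan-2-yl]methyl trifluoromethanesulfonate | O=S(=O)(OC[C@@H]1CC[C@@H](COCc2ccccc2)O1)C(F)(F)F
F3 | step 3 | (3-{[tert-butyl(dimethyl)silyl]oxy}prop-1-yn-1-yl)lithium | [Li]C#CCO[Si](C)(C)C(C)(C)C
F4 | step 3 | {[4-[(2S,5S)-5-[(benzyloxy)methyl]oxolan-2-yl]but-2-yn-1-yl]oxy}(tert-butyl)dimethylsilane | CC(C)(C)[Si](C)(C)OCC#CC[C@@H]1CC[C@@H](COCc2ccccc2)O1
F5 | step 6 | tert-butyl{4-[(2R,5S)-5-(2,2-dibromoethenyl)oxolan-2-yl]butoxy}dimethylsilane | CC(C)(C)[Si](C)(C)OCCCC[C@@H]1CC[C@@H](C=C(Br)Br)O1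
F6 | step 6 | {[(2S,5R)-5-(4-{[tert-butyl(dimethyl)silyl]oxy}butyl)oxolan-2-yl]ethynyl}lithium | CC(C)(C)[Si](C)(C)OCCCC[C@@H]1CC[C@@H](C#C[Li])O1
F7 | step 13 | methyl 4-[(2R,5S)-5-[(3E,9E)-12,12-dibromododeca-3,9,11-trien-1-yn-1-yl]oxolan-2-yl]butanoate | COC(=O)CCC[C@@H]1CC[C@@H](C#C/C=C/CCCC/C=C/C=C(Br)Br)O1
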